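**Plan**

1. Numbering: C1 (geranyl bridgehead), C2–C3–C4 (dione bridge), C5 (prenyl bridgehead), C6 (CMe2), C7 (CH-prenyl), C8 (CH2), C9 (bridging C=O). Ring A = C1–C2–C3–C4–C5–C9, ring B = C1–C8–C7–C6–C5–C9; "exo" at C7 is the face turned away from C2–C4.
2. Enabling feature: ring A can be carried as a 2,6-dimethoxycyclohexa-2,5-diene whose quaternary C5 lies on a mirror plane. Its enol ether bonds C9=C1 and C4=C3 are therefore enantiotopic, and a carbenoid at C8, hung from C5 through C6–C7, reaches either one through a five-membered ring.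
3. Retrosynthetic cuts, in order: C3–aroyl, C1–geranyl, both prenyl C=C bonds (from allyl groups), the C2 oxygen, C7–allyl, then C1–C8 (ring B), C5–allyl and the aryl–C6 bond.
4. Forward: the arene is joined to C6, Birch reduction turns it into ring A as the diene, allylation makes C5 quaternary, the carbenoid step closes ring B, then C7, C2, C1 and C3 are dressed in that order.
5. Stereochemistry: C1 and C5 come from a chiral copper–bis(oxazoline) catalyst choosing one enol ether; C7 from exo-face radical allylation on the rigid bicycle; the bridgehead alkylation at C1 can only retain; the E olefin is bought with geranyl bromide.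

Key step: step 7

Assumption: the sense of induction of the copper–bis(oxazoline) catalyst cannot be predicted with confidence; the ligand is defined as the enantiomer that gives 14, as established by the first run.
Remark: the C5 side chain is carried as allyl (less nucleophilic towards the carbenoid, slower in the C2 oxidation) and becomes prenyl together with the C7 allyl group in one metathesis.
Remark: the β-hydroxy enone of the target is a fast tautomeric pair (enol at C2 or at C4); the route delivers this pair, drawn as the C2 enol.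

Step 1
Reactants: 1 2-bromo-1,3-dimethoxybenzene; 2 isobutyronitrile
Product: 3 2-(2,6-dimethoxyphenyl)-2-methylpropanenitrile
Conditions: Pd(OAc)2 (2 mol %), rac-BINAP (3 mol %), NaN(SiMe3)2 (1.3 equiv), toluene, 100 °C
Reagents that add atoms: none
Why: Palladium-catalysed α-arylation of a nitrile: oxidative addition of 1 to zerovalent palladium, exchange with the sodium keteniminate of 2 and C–C reductive elimination build the quaternary benzylic carbon (future C6), the slim nitrile anion tolerating the two ortho methoxy groups.

Step 2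
Reactants: 3
Product: 5 3-(2,6-dimethoxyphenyl)-3-methylbutan-2-one, via lithium ketimide 4 (not isolated)
Conditions: MeLi (1.5 equiv), Et2O–toluene, 0 → 60 °C; then 2 M aq HCl, 25 °C
Reagents that add atoms: methyllithium, [Li]C; water, O
Why: Addition of an organolithium to a nitrile without α-hydrogen stops at the N-lithio ketimine, which aqueous acid hydrolyses to the methyl ketone (the arene is indifferent to acid at this stage).

Step 3
Reactants: 5
Product: 7 3-(2,6-dimethoxycyclohexa-2,5-dien-1-yl)-3-methylbutan-2-ol, via aryl carbinol 6 (not isolated)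
Conditions: Li (6 equiv), NH3(l)–THF, t-BuOH (6 equiv), −78 → −33 °C; solid NH4Cl, work-up at pH 8
Reagents that add atoms: none
Why: Birch reduction: the ketone is reduced first to its alkoxide, which survives while the resorcinol diether ring takes up two electrons and is protonated at the carbon between the methoxy groups and at the para carbon, leaving both methoxy groups on double bonds; the carbinol centre is racemic and disappears in step 5.

Step 4
Reactants: 7; 8 allyl bromide
Product: 9 3-[2,6-dimethoxy-1-(prop-2-en-1-yl)cyclohexa-2,5-dien-1-yl]-3-methylbutan-2-ol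
Conditions: t-BuLi (2.3 equiv), THF–HMPA, −78 → −40 °C; then 8, −78 → 0 °C
Reagents that add atoms: none
Why: Alkylation of a Birch diene by bis-allylic lithiation (Piers-type): after the hydroxyl proton, tert-butyllithium removes the ring C–H flanked by both enol ethers, helped by the neighbouring lithium alkoxide, and the pentadienyl anion takes allyl bromide at its central carbon to restore the 1,4-diene; C5 stays on the mirror plane, so no stereocentre arises.

Step 5
Reactants: 9
Product: 10 3-[2,6-dimethoxy-1-(prop-2-en-1-yl)cyclohexa-2,5-dien-1-yl]-3-methylbutan-2-one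
Conditions: Dess–Martin periodinane, pyridine, CH2Cl2, 0 → 25 °C
Reagents that add atoms: none
Why: Dess–Martin oxidation of the secondary alcohol under pyridine buffer is neutral enough for the two enol ethers and gives a methyl ketone with a single enolisable position.

Step 6
Reactants: 10
Product: 12 1-diazo-3-[2,6-dimethoxy-1-(prop-2-en-1-yl)cyclohexa-2,5-dien-1-yl]-3-methylbutan-2-one, via trifluoroacetyl diketone 11 (not isolated)
Conditions: LiN(SiMe3)2, THF, −78 °C; CF3CO2CH2CF3; then MsN3, Et3N, H2O (1 equiv), MeCN, 25 °C
Reagents that add atoms: methanesulfonyl azide, CS(=O)(=O)N=[N+]=[N-]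
Why: Detrifluoroacetylative diazo transfer (Danheiser): the kinetic methyl enolate is C-trifluoroacetylated and the resulting 1,3-diketone accepts the diazo group from the sulfonyl azide with loss of the trifluoroacetyl group as its sulfonamide, all under basic conditions that spare the enol ethers.

Step 7
Reactants: 12
Product: 14 (1R,5R)-4-methoxy-6,6-dimethyl-5-(prop-2-en-1-yl)bicyclo[3.3.1]non-3-ene-7,9-dione, via methoxycyclopropane 13 (not isolated)
Conditions: [Cu(MeCN)4]PF6 (10 mol %), 2,2'-(propane-2,2-diyl)bis(4-tert-butyl-4,5-dihydro-1,3-oxazole) (12 mol %; ligand enantiomer chosen for (1R,5R)-14), CH2Cl2, 25 °C, slow addition of 12; then 0.1 M aq HCl–THF, 0 °C, 15 min; NaHCO3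
Reagents that add atoms: water, O
Why: The cationic complex of monovalent copper turns the diazoketone into an electrophilic carbenoid at C8, which adds to the enol ether bond C9=C1 in an asynchronous [2+1] step (new bonds C8–C1 and C8–C9); acid then activates the C7 ketone, the C8–C9 bond of the methoxy/acyl-substituted cyclopropane breaks, and water turns the C9 oxocarbenium ion into the ketone, so that the net new skeletal bond is C1–C8. The closest known reaction type is the copper–bis(oxazoline)-catalysed asymmetric intramolecular cyclopropanation of diazoketones with enol ethers, followed by opening of the donor–acceptor cyclopropane. The cyclopropanation closes the five-membered ketone ring C8–C7–C6–C5–C9 (bicyclo[3.1.0]hexanone mode, the fastest for a three-atom tether), and cleavage of the shared C8–C9 bond enlarges it to the six-membered ring B, bridged across ring A. C1 and C5 are set together when the ligand pocket chooses between the two enantiotopic enol ethers, the cis fusion being forced by the tether, while the C8 and C9 centres of the cyclopropane vanish on opening. The step needs group selectivity between the enol ethers (catalyst), preference for them over the terminal allyl alkene and over C–H insertion (the enol ethers are more nucleophilic and give the smaller ring, and copper rather than rhodium is used), and survival of the second enol ether during opening (the push–pull cyclopropane should open under a cold, brief, dilute acid treatment that an isolated enol ether tolerates).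

Step 8
Reactants: 14
Product: 15 4-methoxy-6,6-dimethyl-9-oxo-5-(prop-2-en-1-yl)bicyclo[3.3.1]nona-3,7-dien-7-yl trifluoromethanesulfonate
Conditions: KN(SiMe3)2 (1.1 equiv), THF, −78 °C; PhNTf2, −78 → 0 °C
Reagents that add atoms: N-phenylbis(trifluoromethanesulfonimide), O=S(=O)(N(c1ccccc1)S(=O)(=O)C(F)(F)F)C(F)(F)F
Why: Kinetic enolate triflation: only the C7 ketone can enolise (towards C8), because the sole α-hydrogen of the C9 ketone is at the bridgehead, so O-sulfonylation marks C7 and tells the two ketones apart.

Step 9
Reactants: 15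
Product: 16 methyl 4-methoxy-6,6-dimethyl-9-oxo-5-(prop-2-en-1-yl)bicyclo[3.3.1]nona-3,7-diene-7-carboxylate
Conditions: Pd(OAc)2 (5 mol %), PPh3 (10 mol %), Et3N, MeOH–DMF, CO (1 atm), 60 °C
Reagents that add atoms: carbon monoxide, [C-]#[O+]; methanol, CO
Why: Palladium-catalysed methoxycarbonylation of an alkenyl triflate (oxidative addition, CO insertion, methanolysis of the acyl palladium) places a carboxyl carbon on C7.

Step 10
Reactants: 16
Product: 17 methyl 4-methoxy-6,6-dimethyl-9-oxo-5-(prop-2-en-1-yl)bicyclo[3.3.1]non-3-ene-7-carboxylate (C7 epimers)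
Conditions: [(Ph3P)CuH]6 (0.4 equiv), toluene, H2O (3 equiv), 25 °C
Reagents that add atoms: none
Why: Conjugate reduction with Stryker's reagent: hydride from monovalent copper adds to C8 of the enoate and the copper enolate is protonated by water, while the isolated C9 ketone, the enol ether and the terminal alkene are left alone; the C7 configuration formed here is of no consequence.

Step 11
Reactants: 17
Product: 18 7-exo-4-methoxy-6,6-dimethyl-9-oxo-5-(prop-2-en-1-yl)bicyclo[3.3.1]non-3-ene-7-carboxylic acid
Conditions: KOH, MeOH–H2O, 70 °C; then cold dilute HCl to pH 4–5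
Reagents that add atoms: potassium hydroxide, [K+].[OH-]
Why: Saponification of the ester; under the basic conditions the ester first epimerises to the exo (equatorial) position, which keeps the carboxyl group away from the acid-sensitive enol ether on work-up, and the C7 centre is in any case erased in step 12.

Step 12
Reactants: 18
Product: 20 4-methoxy-6,6-dimethyl-7-(phenylselanyl)-5-(prop-2-en-1-yl)bicyclo[3.3.1]non-3-en-9-one (C7 epimers), via O-acyl thiohydroxamate 19 (not isolated)
Conditions: N-hydroxypyridine-2-thione, DCC, DMAP (cat.), CH2Cl2, 0 °C, dark; then (PhSe)2, tungsten lamp, 25 °C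
Reagents that add atoms: diphenyl diselenide, c1ccccc1[Se][Se]c1ccccc1
Why: Barton decarboxylation: the O-acyl thiohydroxamate fragments under light to CO2 and the secondary C7 radical, which is captured at selenium by the diselenide, giving a radical precursor at C7 without any reducing agent coming near the C9 ketone.

Step 13
Reactants: 20
Product: 21 7-exo-4-methoxy-6,6-dimethyl-5,7-di(prop-2-en-1-yl)bicyclo[3.3.1]non-3-en-9-one
Conditions: allyltributylstannane (8 equiv), AIBN (0.2 equiv), benzene, 80 °C
Reagents that add atoms: allyltributylstannane, C=CC[Sn](CCCC)(CCCC)CCCC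
Why: Keck radical allylation: the stannyl radical abstracts the phenylselanyl group and the C7 radical adds to the allylstannane on the exo face, because the endo face lies about 3 Å above the C3=C4 bridge, which sets C7 with the allyl group anti to ring A; closure onto the C5 allyl group would need a diequatorial two-atom bridge and is not expected.

Step 14
Reactants: 21
Product: 22 7-exo-4-methoxy-6,6-dimethyl-5,7-di(prop-2-en-1-yl)bicyclo[3.3.1]non-3-ene-2,9-dione
Conditions: Pd(OH)2/C (10 mol %), t-BuOOH (5 equiv), Cs2CO3, CH2Cl2, 0 → 25 °C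
Reagents that add atoms: tert-butyl hydroperoxide, CC(C)(C)OO
Why: Allylic C–H oxidation with tert-butyl hydroperoxide: the C2 hydrogens, allylic to the electron-rich enol ether, are abstracted in preference to those of the two terminal allyl groups, and the C2 peroxide collapses under base (Kornblum–DeLaMare) to the vinylogous ester.

Step 15
Reactants: 22
Product: 23 7-exo-4-methoxy-6,6-dimethyl-5,7-bis(3-methylbut-2-en-1-yl)bicyclo[3.3.1]non-3-ene-2,9-dione
Conditions: second-generation Grubbs catalyst (H2IMes)(PCy3)Cl2Ru=CHPh (10 mol %), 2-methylbut-2-ene–CH2Cl2, 40 °C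
Reagents that add atoms: 2-methylbut-2-ene, CC=C(C)C
Why: Olefin cross-metathesis of both terminal allyl groups with 2-methylbut-2-ene exchanges =CH2 for =CMe2; the electron-poor vinylogous ester double bond does not take part and no stereocentre is touched.

Step 16
Reactants: 23; 24 geranyl bromide
Product: 25 1-[(2E)-3,7-dimethylocta-2,6-dien-1-yl] derivative of 23
Conditions: LiN(i-Pr)2 (1.3 equiv), THF, −78 °C; then 24, −78 → −20 °C
Reagents that add atoms: none
Why: Bridgehead lithiation and alkylation: the C1 hydrogen, acidified inductively by the C2 and C9 carbonyl groups, is removed in preference to the vinylic C3 hydrogen, and the carbanion is alkylated by geranyl bromide in an SN2 reaction with retention, the only outcome open to a bridgehead, the E olefin being untouched.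

Step 17
Reactants: 26 3,4-dihydroxybenzoic acid
Product: 27 tert-butyldimethylsilyl 3,4-bis(tert-butyldimethylsilyloxy)benzoate
Conditions: TBSCl (3.5 equiv), imidazole, DMF, 25 °C
Reagents that add atoms: tert-butyldimethylsilyl chloride, CC(C)(C)[Si](C)(C)Cl
Why: Silylation of both phenols and of the carboxylic acid by the silyl chloride with imidazole as nucleophilic catalyst and base.

Step 18
Reactants: 27
Product: 28 3,4-bis(tert-butyldimethylsilyloxy)benzoyl chloride
Conditions: (COCl)2, DMF (cat.), CH2Cl2, 0 → 25 °C
Reagents that add atoms: oxalyl chloride, O=C(Cl)C(=O)Cl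
Why: Silyl esters are converted directly into acid chlorides by oxalyl chloride with catalytic DMF (Vilsmeier-type activation) under neutral conditions that leave the aryl silyl ethers intact.

Step 19
Reactants: 25; 28
Product: 29 3-[3,4-bis(tert-butyldimethylsilyloxy)benzoyl] derivative of 25
Conditions: lithium 2,2,6,6-tetramethylpiperidide (1.5 equiv), THF, −78 °C; then 28, −78 → −40 °C
Reagents that add atoms: none
Why: Vinylic deprotonation and acylation: the hindered amide base removes the C3 hydrogen between the C2 carbonyl and the C4 methoxy group, the only acidic site left, and the vinyllithium is C-acylated by the aroyl chloride.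

Step 20
Reactants: 29
Product: 31 CNP0160101.3, via catechol methyl ether 30 (not isolated)
Conditions: LiOH·H2O (10 equiv), 1,4-dioxane–H2O, 90 °C, argon; then cold 1 M HCl
Reagents that add atoms: lithium hydroxide, [Li+].[OH-]
Why: Hydroxide cleaves the two aryl silyl ethers at silicon and then displaces methoxide at C4 of the 2-acyl vinylogous ester by addition–elimination, releasing the enolised β-triketone; no stereocentre is involved and air is excluded to protect the catecholate.

**Compound list**

1 | 2-bromo-1,3-dimethoxybenzene | COc1cccc(OC)c1Br | starting material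
2 | isobutyronitrile (2-methylpropanenitrile) | CC(C)C#N | starting material
3 | 2-(2,6-dimethoxyphenyl)-2-methylpropanenitrile | COc1cccc(OC)c1C(C)(C)C#N | intermediate
4 | N-lithio ketimine of 5 (lithium ketimide; not isolated) | [Li]N=C(C)C(C)(C)c1c(OC)cccc1OC | intermediate
5 | 3-(2,6-dimethoxyphenyl)-3-methylbutan-2-one | CC(=O)C(C)(C)c1c(OC)cccc1OC | intermediate
6 | 3-(2,6-dimethoxyphenyl)-3-methylbutan-2-ol, racemic, present as its lithium alkoxide (not isolated) | CC(O)C(C)(C)c1c(OC)cccc1OC | intermediate
7 | 3-(2,6-dimethoxycyclohexa-2,5-dien-1-yl)-3-methylbutan-2-ol, racemic | CC(O)C(C)(C)C1C(OC)=CCC=C1OC | intermediate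
8 | allyl bromide (3-bromoprop-1-ene) | C=CCBr | starting material
9 | 3-[2,6-dimethoxy-1-(prop-2-en-1-yl)cyclohexa-2,5-dien-1-yl]-3-methylbutan-2-ol, racemic | CC(O)C(C)(C)C1(CC=C)C(OC)=CCC=C1OC | intermediate
10 | 3-[2,6-dimethoxy-1-(prop-2-en-1-yl)cyclohexa-2,5-dien-1-yl]-3-methylbutan-2-one | CC(=O)C(C)(C)C1(CC=C)C(OC)=CCC=C1OC | intermediate
11 | 1,1,1-trifluoro-5-[2,6-dimethoxy-1-(prop-2-en-1-yl)cyclohexa-2,5-dien-1-yl]-5-methylhexane-2,4-dione (not isolated) | O=C(CC(=O)C(C)(C)C1(CC=C)C(OC)=CCC=C1OC)C(F)(F)F | intermediate
12 | 1-diazo-3-[2,6-dimethoxy-1-(prop-2-en-1-yl)cyclohexa-2,5-dien-1-yl]-3-methylbutan-2-one (achiral; C5 on the mirror plane) | [N-]=[N+]=CC(=O)C(C)(C)C1(CC=C)C(OC)=CCC=C1OC | intermediate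
13 | methoxycyclopropane: tricyclic ketone in which C8 is bonded to C1, C7 and C9, C9 carries OMe, rings cis-fused on the side of C6 (not isolated) | [C@H]12C(=O)C(C)(C)[C@]3(CC=C)C(OC)=CC[C@H]1[C@]23OC | intermediate
14 | (1R,5R)-4-methoxy-6,6-dimethyl-5-(prop-2-en-1-yl)bicyclo[3.3.1]non-3-ene-7,9-dione | [C@H]12CC(=O)C(C)(C)[C@](CC=C)(C(OC)=CC1)C2=O | intermediate
15 | C7 enol triflate of 14 (C7=C8; bridgeheads arranged as in 14) | [C@H]12C=C(OS(=O)(=O)C(F)(F)F)C(C)(C)[C@](CC=C)(C(OC)=CC1)C2=O | intermediate
16 | methyl 7-ene-7-carboxylate (C7=C8; bridgeheads as in 14) | [C@H]12C=C(C(=O)OC)C(C)(C)[C@](CC=C)(C(OC)=CC1)C2=O | intermediate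
17 | saturated methyl 7-carboxylate, mixture of C7 epimers (bridgeheads as in 14) | [C@H]12CC(C(=O)OC)C(C)(C)[C@](CC=C)(C(OC)=CC1)C2=O | intermediate
18 | 7-exo carboxylic acid (carboxyl anti to ring A; bridgeheads as in 14) | [C@H]12C[C@@H](C(=O)O)C(C)(C)[C@](CC=C)(C(OC)=CC1)C2=O | intermediate
19 | 2-thioxopyridin-1(2H)-yl ester of 18 (Barton ester; not isolated) | [C@H]12C[C@@H](C(=O)ON3C=CC=CC3=S)C(C)(C)[C@](CC=C)(C(OC)=CC1)C2=O | intermediate
20 | 7-(phenylselanyl) compound, mixture of C7 epimers (bridgeheads as in 14) | [C@H]12CC([Se]c3ccccc3)C(C)(C)[C@](CC=C)(C(OC)=CC1)C2=O | intermediate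
21 | 7-exo-allyl, 5-allyl, 4-methoxy enol ether, C9 ketone (bridgeheads as in 14) | [C@H]12C[C@@H](CC=C)C(C)(C)[C@](CC=C)(C(OC)=CC1)C2=O | intermediate
22 | vinylogous ester: C2 ketone, C3=C4, 4-methoxy; 5-allyl, 7-exo-allyl | [C@H]12C[C@@H](CC=C)C(C)(C)[C@](CC=C)(C(OC)=CC1=O)C2=O | intermediate
23 | 5-prenyl, 7-exo-prenyl vinylogous ester | [C@H]12C[C@@H](CC=C(C)C)C(C)(C)[C@](CC=C(C)C)(C(OC)=CC1=O)C2=O | intermediate
24 | geranyl bromide, (2E)-1-bromo-3,7-dimethylocta-2,6-diene | CC(C)=CCC/C(C)=C/CBr | starting material
25 | 1-geranyl derivative of 23 (geranyl in place of the bridgehead hydrogen) | CC(C)=CCC/C(C)=C/C[C@]12C[C@@H](CC=C(C)C)C(C)(C)[C@](CC=C(C)C)(C(OC)=CC1=O)C2=O | intermediate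
26 | 3,4-dihydroxybenzoic acid | O=C(O)c1ccc(O)c(O)c1 | starting material
27 | tert-butyldimethylsilyl 3,4-bis(tert-butyldimethylsilyloxy)benzoate | CC(C)(C)[Si](C)(C)OC(=O)c1ccc(O[Si](C)(C)C(C)(C)C)c(O[Si](C)(C)C(C)(C)C)c1 | intermediate
28 | 3,4-bis(tert-butyldimethylsilyloxy)benzoyl chloride | O=C(Cl)c1ccc(O[Si](C)(C)C(C)(C)C)c(O[Si](C)(C)C(C)(C)C)c1 | intermediate
29 | 3-[3,4-bis(tert-butyldimethylsilyloxy)benzoyl] derivative of 25 | CC(C)=CCC/C(C)=C/C[C@]12C[C@@H](CC=C(C)C)C(C)(C)[C@](CC=C(C)C)(C(OC)=C(C(=O)c3ccc(O[Si](C)(C)C(C)(C)C)c(O[Si](C)(C)C(C)(C)C)c3)C1=O)C2=O | intermediate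
30 | 3-(3,4-dihydroxybenzoyl) 4-methyl ether (not isolated) | CC(C)=CCC/C(C)=C/C[C@]12C[C@@H](CC=C(C)C)C(C)(C)[C@](CC=C(C)C)(C(OC)=C(C(=O)c3ccc(O)c(O)c3)C1=O)C2=O | intermediate
31 | CNP0160101.3: (1S,5S,7R)-3-(3,4-dihydroxybenzoyl)-1-geranyl-2-hydroxy-6,6-dimethyl-5,7-diprenylbicyclo[3.3.1]non-2-ene-4,9-dione (drawn tautomer) | CC(C)=CCC/C(C)=C/C[C@]12C[C@@H](CC=C(C)C)C(C)(C)[C@](CC=C(C)C)(C(=O)C(C(=O)c3ccc(O)c(O)c3)=C1O)C2=O | target

**Step count**

Total: 20 steps. Longest linear sequence: 18 steps (steps 1–16, 19 and 20); steps 17 and 18 prepare the aroyl chloride.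

**Steps most likely to fail**

Step 4. Removal of the crowded ring hydrogen next to the quaternary C6 may be slow, and the pentadienyl anion, shielded at its central carbon, may take the allyl group at a terminal carbon or be quenched unchanged. The fallback makes the two neighbouring quaternary carbons in the opposite order. Commercial 1,5-dimethoxycyclohexa-1,4-diene is lithiated (t-BuLi, THF–HMPA, −78 °C) and alkylated with allyl bromide 8 to give 1,5-dimethoxy-6-(prop-2-en-1-yl)cyclohexa-1,4-diene F1. A second lithiation at the same, still uncrowded carbon and alkylation with methyl bromoacetate gives methyl 2-[2,6-dimethoxy-1-(prop-2-en-1-yl)cyclohexa-2,5-dien-1-yl]acetate F2. Two rounds of LiN(i-Pr)2 and MeI in one flask, by way of methyl 2-[2,6-dimethoxy-1-(prop-2-en-1-yl)cyclohexa-2,5-dien-1-yl]propanoate F3 (not isolated), build the gem-dimethyl carbon in methyl 2-[2,6-dimethoxy-1-(prop-2-en-1-yl)cyclohexa-2,5-dien-1-yl]-2-methylpropanoate F4. (Trimethylsilyl)methyllithium then adds once to the ester; the resulting 3-[2,6-dimethoxy-1-(prop-2-en-1-yl)cyclohexa-2,5-dien-1-yl]-3-methyl-1-(trimethylsilyl)butan-2-one F5 (not isolated) is held as its enolate until methanol removes the silyl group and gives 10. This path sets out from 8 and rejoins the route at 10; steps 1 to 5 fall away.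

Step 7. The catalyst may discriminate incompletely between the two enantiotopic enol ethers, or the surviving enol ether may be hydrolysed while the cyclopropane is opened. The fallback changes the carbenoid precursor to an α-diazo-β-keto sulfone, the substrate class for which copper–bis(oxazoline) cyclopropanation is most selective and whose doubly activated cyclopropane opens without aqueous mineral acid. From 10, LiN(SiMe3)2 (2 equiv) and benzenesulfonyl fluoride give 3-[2,6-dimethoxy-1-(prop-2-en-1-yl)cyclohexa-2,5-dien-1-yl]-3-methyl-1-(phenylsulfonyl)butan-2-one F6. Diazo transfer (4-acetamidobenzenesulfonyl azide, Et3N, MeCN) gives the 1-diazo-1-(phenylsulfonyl) ketone F7. The same copper catalyst, using the ligand enantiomer that leads from F7 to 14, gives the 8-(phenylsulfonyl)methoxycyclopropane F8 (not isolated), which opens on moist silica gel to the 8-(phenylsulfonyl) derivative of 14, F9. Aluminium amalgam Al(Hg) in aqueous THF removes the sulfonyl group next to the C7 ketone and returns 14. This path sets out from 10 and rejoins the route at 14.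

Step 13. Allyl transfer to the hindered secondary radical next to C6 may be slow enough for hydrogen capture or C5–C6 scission to compete, and a boat-like radical could accept the allyl group on the endo face. The fallback sets C7 by equilibrium and grows the side chain with retention. Acid 18, exo after the base equilibration of step 11, is converted with 1-chloro-N,N,2-trimethylprop-1-en-1-amine into the 7-exo acid chloride F10 (not isolated) and with diazomethane into the 7-exo diazomethyl ketone F11. Silver benzoate and triethylamine in aqueous THF bring about the Wolff rearrangement, in which C7 migrates with retention, to the 7-exo acetic acid F12. Its N-hydroxyphthalimide ester F13 (N,N'-diisopropylcarbodiimide, DMAP) undergoes nickel-catalysed decarboxylative vinylation (NiCl2·glyme, 2,2'-bipyridine, vinylzinc chloride) at the primary carbon, where no stereocentre is at stake, and gives 21. This path sets out from 18 and rejoins the route at 21; steps 12 and 13 fall away.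

**Further compounds**

F1 | step 4 | 1,5-dimethoxy-6-(prop-2-en-1-yl)cyclohexa-1,4-diene | COC1=CCC=C(OC)C1CC=C
F2 | step 4 | methyl 2-[2,6-dimethoxy-1-(prop-2-en-1-yl)cyclohexa-2,5-dien-1-yl]acetate | COC(=O)CC1(CC=C)C(OC)=CCC=C1OC
F3 | step 4 | methyl 2-[2,6-dimethoxy-1-(prop-2-en-1-yl)cyclohexa-2,5-dien-1-yl]propanoate (not isolated) | COC(=O)C(C)C1(CC=C)C(OC)=CCC=C1OC
F4 | step 4 | methyl 2-[2,6-dimethoxy-1-(prop-2-en-1-yl)cyclohexa-2,5-dien-1-yl]-2-methylpropanoate | COC(=O)C(C)(C)C1(CC=C)C(OC)=CCC=C1OC
F5 | step 4 | 3-[2,6-dimethoxy-1-(prop-2-en-1-yl)cyclohexa-2,5-dien-1-yl]-3-methyl-1-(trimethylsilyl)butan-2-one (not isolated) | C[Si](C)(C)CC(=O)C(C)(C)C1(CC=C)C(OC)=CCC=C1OC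
F6 | step 7 | 3-[2,6-dimethoxy-1-(prop-2-en-1-yl)cyclohexa-2,5-dien-1-yl]-3-methyl-1-(phenylsulfonyl)butan-2-one | O=C(CS(=O)(=O)c1ccccc1)C(C)(C)C1(CC=C)C(OC)=CCC=C1OC
F7 | step 7 | 1-diazo-3-[2,6-dimethoxy-1-(prop-2-en-1-yl)cyclohexa-2,5-dien-1-yl]-3-methyl-1-(phenylsulfonyl)butan-2-one | [N-]=[N+]=C(C(=O)C(C)(C)C1(CC=C)C(OC)=CCC=C1OC)S(=O)(=O)c1ccccc1
F8 | step 7 | 8-(phenylsulfonyl) analogue of methoxycyclopropane 13 (not isolated) | [C@]12(S(=O)(=O)c4ccccc4)C(=O)C(C)(C)[C@]3(CC=C)C(OC)=CC[C@H]1[C@]23OC
F9 | step 7 | 8-(phenylsulfonyl) derivative of 14 (C8 epimers) | [C@H]12C(S(=O)(=O)c3ccccc3)C(=O)C(C)(C)[C@](CC=C)(C(OC)=CC1)C2=O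
F10 | step 13 | 7-exo acid chloride of 18 (not isolated) | [C@H]12C[C@@H](C(=O)Cl)C(C)(C)[C@](CC=C)(C(OC)=CC1)C2=O
F11 | step 13 | 7-exo diazoacetyl compound (diazomethyl ketone of 18) | [C@H]12C[C@@H](C(=O)C=[N+]=[N-])C(C)(C)[C@](CC=C)(C(OC)=CC1)C2=O
F12 | step 13 | 7-exo acetic acid (one-carbon homologue of 18) | [C@H]12C[C@@H](CC(=O)O)C(C)(C)[C@](CC=C)(C(OC)=CC1)C2=O
F13 | step 13 | N-hydroxyphthalimide ester of F12 | [C@H]12C[C@@H](CC(=O)ON3C(=O)c4ccccc4C3=O)C(C)(C)[C@](CC=C)(C(OC)=CC1)C2=O
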